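**Retrosynthetic overview**

- The target is a 6-hydroxyisoflavone. Its last precursors are the 6-O-benzyl chromone and, before that, a 4-siloxy-4H-chromene that is oxidized at C4.
- The strategy rests on the C2=C3 bond of ring C. It is the only non-aromatic C=C bond, with C2 on O1 and C3 carrying ring B, so ring C opens to an aryl vinyl ether (O1–C2) and a 1-arylvinyl carbinol (C3–C4).
- Ring C is the only ring formed. It is closed at C2=C3 by ring-closing metathesis, at the silyl ether oxidation level.
- The diene comes from a 2-(vinyloxy)benzaldehyde (ring A plus C4) and a 1-arylvinyllithium (C3 plus ring B) made by a Shapiro reaction; the C3–C4 bond is made by carbonyl addition.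
- The aldehyde comes from 4-(benzyloxy)-3-methoxyphenol by ortho-formylation and O-vinylation. Rings A and B are bought.

Key step: step 6

Remark: the target has no stereocenter; the carbinol carbon (future C4) is carried as a racemate and is removed by oxidation. 4-(Benzyloxy)-3-methoxyphenol is taken as a catalogue compound.

**Step 1**
Reactants: 1 4-(benzyloxy)-3-methoxyphenol
Product: 2 5-(benzyloxy)-2-hydroxy-4-methoxybenzaldehyde
Conditions: MgCl2 (anhydrous), Et3N, (CH2O)n, MeCN, reflux; then 1 M HCl
Reagents that add atoms: paraformaldehyde (as formaldehyde), C=O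
Why: Magnesium-mediated ortho-formylation of a phenol (Casnati–Skattebøl): the chelated magnesium phenoxide directs C–C bond formation to an ortho carbon only, the site para to the methoxy group is preferred over the one wedged between two oxygens, and excess formaldehyde accepts hydride to give the aldehyde oxidation level.

**Step 2**
Reactants: 2 5-(benzyloxy)-2-hydroxy-4-methoxybenzaldehyde; 3 vinyl acetate
Product: 4 5-(benzyloxy)-2-(ethenyloxy)-4-methoxybenzaldehyde
Conditions: [Ir(cod)Cl]2 (2 mol %), Na2CO3 (0.6 equiv), toluene, 100 °C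
Reagents that add atoms: none
Why: Iridium-catalyzed transfer vinylation of a phenol with vinyl acetate (O–H addition across the vinyl ester on monovalent iridium, then loss of acetate, which Na2CO3 takes up) is established for phenols and should leave the aldehyde and the benzyl and methyl ethers untouched.

**Step 3**
Reactants: 5 1-(3,4,5-trimethoxyphenyl)ethan-1-one (3',4',5'-trimethoxyacetophenone)
Product: 6 (E)-N'-[1-(3,4,5-trimethoxyphenyl)ethylidene]-2,4,6-tri(propan-2-yl)benzenesulfonohydrazide
Conditions: 2,4,6-triisopropylbenzenesulfonohydrazide, HCl (cat.), MeOH, rt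
Reagents that add atoms: 2,4,6-triisopropylbenzenesulfonohydrazide, CC(C)c1cc(C(C)C)c(S(=O)(=O)NN)c(C(C)C)c1
Why: Acid-catalyzed condensation of a ketone with an arenesulfonyl hydrazide; the E hydrazone, with the sulfonamide nitrogen anti to the aryl group and syn to the methyl group, should predominate and is the geometry the next step needs.

**Step 4**
Reactants: 6 (E)-N'-[1-(3,4,5-trimethoxyphenyl)ethylidene]-2,4,6-tri(propan-2-yl)benzenesulfonohydrazide; 4 5-(benzyloxy)-2-(ethenyloxy)-4-methoxybenzaldehyde
Product: 8 racemic 1-[5-(benzyloxy)-2-(ethenyloxy)-4-methoxyphenyl]-2-(3,4,5-trimethoxyphenyl)prop-2-en-1-ol, via 1-(3,4,5-trimethoxyphenyl)ethenyllithium 7 (not isolated)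
Conditions: 6 (1.3 equiv), n-BuLi (2.6 equiv), THF, −78 → 0 °C; then 4, −78 °C; H2O
Reagents that add atoms: none
Why: Shapiro reaction: double deprotonation of the trisylhydrazone (N–H, then the syn methyl C–H) and loss of sulfinate and N2 at 0 °C should give the 1-arylvinyllithium, which adds 1,2 to the non-enolizable aldehyde at −78 °C; the carbinol stereocenter (future C4) forms without control as a racemate, which does not matter because step 7 oxidizes it away.

**Step 5**
Reactants: 8 racemic 1-[5-(benzyloxy)-2-(ethenyloxy)-4-methoxyphenyl]-2-(3,4,5-trimethoxyphenyl)prop-2-en-1-ol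
Product: 9 racemic tert-butyl({1-[5-(benzyloxy)-2-(ethenyloxy)-4-methoxyphenyl]-2-(3,4,5-trimethoxyphenyl)prop-2-en-1-yl}oxy)dimethylsilane
Conditions: TBSCl, imidazole, DMAP (cat.), DMF, rt → 40 °C
Reagents that add atoms: tert-butyldimethylsilyl chloride, CC(C)(C)[Si](C)(C)Cl
Why: Standard silylation of a secondary alcohol with TBSCl and imidazole under basic conditions, chosen over a silyl triflate to spare the acid-sensitive aryl vinyl ether and the ionization-prone benzylic, allylic carbinol; the stereocenter is not touched.

**Step 6**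
Reactants: 9 racemic tert-butyl({1-[5-(benzyloxy)-2-(ethenyloxy)-4-methoxyphenyl]-2-(3,4,5-trimethoxyphenyl)prop-2-en-1-yl}oxy)dimethylsilane
Product: 10 racemic tert-butyl{[6-(benzyloxy)-7-methoxy-3-(3,4,5-trimethoxyphenyl)-4H-chromen-4-yl]oxy}dimethylsilane
Conditions: second-generation Grubbs catalyst RuCl2(=CHPh)(H2IMes)(PCy3) (10 mol %), toluene (5 mM), 80 °C, Ar sparge
Reagents that add atoms: none
Why: Ring-closing olefin metathesis by the Chauvin mechanism: the benzylidene exchanges onto the unhindered O-vinyl group to give a ruthenium aryloxycarbene at C2, this adds intramolecularly across the 1,1-disubstituted C3=CH2 bond, and the ruthenacyclobutane cycloreverts to the C2=C3 enol ether and Ru=CH2, which re-enters the cycle with loss of ethene. The closest known reactions are metathesis ring closures of aryl vinyl or propenyl ethers onto ortho alkenyl side chains to give 4H-chromenes and benzofurans, and ring closures onto 1,1-disubstituted styrenes; because both demands are combined here and aryloxycarbenes turn over slowly, the N-heterocyclic-carbene catalyst and heating in toluene are used. Ring C closes as a six-membered ring through the carbene–alkene [2+2] and retro-[2+2] sequence, with both reacting groups held ortho to each other on ring A. No stereocenter is created; C4 is already present as a racemate and is removed in step 7. The step needs ring closure to win over cross-metathesis and over migration of the 1,1-disubstituted double bond toward the siloxy carbon; high dilution, removal of ethene in the argon stream, the ortho tethers and the conjugated styrene-type enol ether formed on closure should secure this. The carbinol is kept as its silyl ether so that the alkene partner is not an electron-poor, polymerizable alpha-aryl enone.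

**Step 7**
Reactants: 10 racemic tert-butyl{[6-(benzyloxy)-7-methoxy-3-(3,4,5-trimethoxyphenyl)-4H-chromen-4-yl]oxy}dimethylsilane
Product: 11 6-(benzyloxy)-7-methoxy-3-(3,4,5-trimethoxyphenyl)-4H-chromen-4-one
Conditions: DDQ (1.2 equiv), CH2Cl2–H2O (18:1), 0 °C → rt
Reagents that add atoms: none
Why: DDQ oxidation of a benzylic, allylic silyl ether to the carbonyl compound: hydride abstraction from C4–H (benzylic to the para-methoxy-substituted ring A, alpha to the siloxy oxygen and vinylogously alpha to O1) should give an aromatic benzopyrylium-type cation whose O–Si bond is then cleaved by water, so the carbinol oxygen becomes the chromone carbonyl oxygen while the aryl benzyl ether is inert to DDQ under these conditions.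

**Step 8**
Reactants: 11 6-(benzyloxy)-7-methoxy-3-(3,4,5-trimethoxyphenyl)-4H-chromen-4-one
Product: 12 6-hydroxy-7-methoxy-3-(3,4,5-trimethoxyphenyl)-4H-chromen-4-one (CNP0248931.0)
Conditions: H2 (1 atm), Pd/C (10 %), EtOAc–MeOH, rt, stopped after one equivalent of H2
Reagents that add atoms: none
Why: Catalytic hydrogenolysis of an aryl benzyl ether over Pd/C; the chromone C2=C3 bond is a vinylogous ester conjugated to two aryl rings and is reduced much more slowly, so the C6 phenol should be freed without forming the isoflavanone.

**Compound list**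

1 | 4-(benzyloxy)-3-methoxyphenol | COc1cc(O)ccc1OCc1ccccc1 | starting material
2 | 5-(benzyloxy)-2-hydroxy-4-methoxybenzaldehyde | COc1cc(O)c(C=O)cc1OCc1ccccc1 | intermediate
3 | vinyl acetate (ethenyl acetate) | CC(=O)OC=C | starting material
4 | 5-(benzyloxy)-2-(ethenyloxy)-4-methoxybenzaldehyde | COc1cc(OC=C)c(C=O)cc1OCc1ccccc1 | intermediate
5 | 1-(3,4,5-trimethoxyphenyl)ethan-1-one | CC(=O)c1cc(OC)c(OC)c(OC)c1 | starting material
6 | (E)-N'-[1-(3,4,5-trimethoxyphenyl)ethylidene]-2,4,6-tri(propan-2-yl)benzenesulfonohydrazide | C/C(=N\NS(=O)(=O)c1c(C(C)C)cc(C(C)C)cc1C(C)C)c1cc(OC)c(OC)c(OC)c1 | intermediate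
7 | 1-(3,4,5-trimethoxyphenyl)ethenyllithium (formed in the flask, not isolated) | [Li]C(=C)c1cc(OC)c(OC)c(OC)c1 | intermediate
8 | racemic 1-[5-(benzyloxy)-2-(ethenyloxy)-4-methoxyphenyl]-2-(3,4,5-trimethoxyphenyl)prop-2-en-1-ol | COc1cc(OC=C)c(C(O)C(=C)c2cc(OC)c(OC)c(OC)c2)cc1OCc1ccccc1 | intermediate
9 | racemic tert-butyl({1-[5-(benzyloxy)-2-(ethenyloxy)-4-methoxyphenyl]-2-(3,4,5-trimethoxyphenyl)prop-2-en-1-yl}oxy)dimethylsilane | COc1cc(OC=C)c(C(O[Si](C)(C)C(C)(C)C)C(=C)c2cc(OC)c(OC)c(OC)c2)cc1OCc1ccccc1 | intermediate
10 | racemic tert-butyl{[6-(benzyloxy)-7-methoxy-3-(3,4,5-trimethoxyphenyl)-4H-chromen-4-yl]oxy}dimethylsilane | COc1cc2OC=C(c3cc(OC)c(OC)c(OC)c3)C(O[Si](C)(C)C(C)(C)C)c2cc1OCc1ccccc1 | intermediate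
11 | 6-(benzyloxy)-7-methoxy-3-(3,4,5-trimethoxyphenyl)-4H-chromen-4-one | COc1cc2occ(-c3cc(OC)c(OC)c(OC)c3)c(=O)c2cc1OCc1ccccc1 | intermediate
12 | 6-hydroxy-7-methoxy-3-(3,4,5-trimethoxyphenyl)-4H-chromen-4-one | COc1cc2occ(-c3cc(OC)c(OC)c(OC)c3)c(=O)c2cc1O | target

**Step count**

Total steps: 8. Longest linear sequence: 7 steps (steps 1, 2, 4, 5, 6, 7, 8 from phenol 1); step 3 is the side branch from ketone 5.

**Steps most likely to fail**

Step 6. The catalyst may rest as the slow aryloxycarbene without engaging the hindered 1,1-disubstituted alkene, so that the diene is returned or its double bond migrates before closure. The fallback closes ring C by conjugate addition instead of metathesis and sets out from alcohol 8. MnO2 in CH2Cl2 should oxidize the carbinol to 1-[5-(benzyloxy)-2-(ethenyloxy)-4-methoxyphenyl]-2-(3,4,5-trimethoxyphenyl)prop-2-en-1-one F1. Dilute HCl in THF should then hydrolyze the aryl vinyl ether to 1-[5-(benzyloxy)-2-hydroxy-4-methoxyphenyl]-2-(3,4,5-trimethoxyphenyl)prop-2-en-1-one F2. On brief treatment with K2CO3 in MeOH this phenol should close by 6-endo oxa-Michael addition to racemic 6-(benzyloxy)-7-methoxy-3-(3,4,5-trimethoxyphenyl)-2,3-dihydro-4H-chromen-4-one F3. Dehydrogenation of this isoflavanone with DDQ in dioxane at reflux comes back to the route at 11.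

Step 7. Ionization of the siloxy group may compete with hydride abstraction, or DDQ may attack the electron-rich rings. The fallback separates deprotection from oxidation and sets out from 10. TBAF in THF at 0 °C should give 6-(benzyloxy)-7-methoxy-3-(3,4,5-trimethoxyphenyl)-4H-chromen-4-ol F4, which is not stored but oxidized at once with MnO2 in CH2Cl2 as an allylic, benzylic alcohol, coming back to the route at 11.

Step 2. Vinyl transfer to the hydrogen-bonded, deactivated salicylaldehyde phenol may be slow, and acetic acid may add across the new vinyl ether. The fallback replaces transfer vinylation by a copper-mediated oxidative C–O coupling of Chan–Lam type. It sets out from 2 with 2,4,6-trivinylcyclotriboroxane–pyridine complex, Cu(OAc)2 and pyridine in CH2Cl2 at rt under air, and comes back to the route at 4 without any new compound.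

**Further compounds**

F1 | step 6 | 1-[5-(benzyloxy)-2-(ethenyloxy)-4-methoxyphenyl]-2-(3,4,5-trimethoxyphenyl)prop-2-en-1-one | COc1cc(OC=C)c(C(=O)C(=C)c2cc(OC)c(OC)c(OC)c2)cc1OCc1ccccc1
F2 | step 6 | 1-[5-(benzyloxy)-2-hydroxy-4-methoxyphenyl]-2-(3,4,5-trimethoxyphenyl)prop-2-en-1-one | COc1cc(O)c(C(=O)C(=C)c2cc(OC)c(OC)c(OC)c2)cc1OCc1ccccc1
F3 | step 6 | racemic 6-(benzyloxy)-7-methoxy-3-(3,4,5-trimethoxyphenyl)-2,3-dihydro-4H-chromen-4-one | COc1cc2OCC(c3cc(OC)c(OC)c(OC)c3)C(=O)c2cc1OCc1ccccc1
F4 | step 7 | racemic 6-(benzyloxy)-7-methoxy-3-(3,4,5-trimethoxyphenyl)-4H-chromen-4-ol | COc1cc2OC=C(c3cc(OC)c(OC)c(OC)c3)C(O)c2cc1OCc1ccccc1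
F0 | step 2 | none | none
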